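## Retrosynthetic overview

- The target is unmasked last: two aryl formyl groups by ortho-lithiation/DMF, then acid removal of three MOM ethers and one TES ether.
- The C4 carbinol comes from a Wharton transposition of a 3,4-epoxy-2-ketone followed by hydrogenation; the C4–O bond is set earlier by a hydroxyl-directed epoxidation.
- Key disconnection C1–C9': intermolecular Michael addition of the lithium enolate of a 3,4-epoxy-eudesman-2-one to an isobutyl o-quinone methide, released in situ from a salicylaldehyde Boc carbonate and i-BuMgBr.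
- The epoxy ketone comes from ent-carissone by reductive triflation, triflate reduction (to the TES ether of ent-α-eudesmol), allylic oxidation, hydride reduction and directed epoxidation.
- Ring order: ring B is bought as (S)-carvone; ring A is annulated onto it by a chiral-imine Michael addition to ethyl vinyl ketone and aldol condensation (Robinson annulation); the aromatic ring is bought as 2,4,6-trihydroxybenzaldehyde.

Assumption: eudesmane numbering is used for the decalin (C10 carries the angular methyl, C4 the carbinol, C7 the hydroxyisopropyl group, C1 the side chain), C9' is the benzylic carbon, and "Me face" means the decalin face that carries the C10 methyl.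

## Route

Step 1
Reactants: 1 (S)-(+)-carvone
Product: 2 (2S,5S)-dihydrocarvone (used together with its minor 2-epimer)
Conditions: Zn dust, KOH, EtOH–H2O, reflux
Reagents that add atoms: none
Why: Dissolving-metal conjugate reduction of the enone leaves the isolated isopropenyl group and the C5 stereocenter untouched, and the C2 mixture does not matter because C2 becomes planar in the next steps.

Step 2
Reactants: 2 (2S,5S)-dihydrocarvone; 3 (S)-1-phenylethylamine
Product: 4 imine (1S)-N-[(5S)-2-methyl-5-(prop-1-en-2-yl)cyclohexylidene]-1-phenylethanamine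
Conditions: TsOH (cat.), toluene, Dean–Stark, reflux; used crude
Reagents that add atoms: none
Why: Acid-catalysed imine condensation with azeotropic removal of water is routine for 2-alkylcyclohexanones and introduces the chiral auxiliary without touching C5.

Step 3
Reactants: 4 imine; 5 ethyl vinyl ketone
Product: 7 (2R,5S)-2-methyl-2-(3-oxopentyl)-5-(prop-1-en-2-yl)cyclohexan-1-one, via Michael adduct imine 6 (not isolated)
Conditions: THF, 45 °C, 3 d; then 10% aq. AcOH, rt
Reagents that add atoms: water, O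
Why: d'Angelo asymmetric Michael addition: the more substituted secondary enamine tautomer adds to the enone through an aza-ene-like transition state on the face away from the phenyl group, so the (S)-auxiliary fixes the quaternary carbon as R (methyl cis to isopropenyl, the mirror image of the known (R)-amine/(+)-dihydrocarvone route to (+)-α-cyperone), and hydrolysis releases the amine.

Step 4
Reactants: 7 diketone
Product: 9 ent-α-cyperone [(7S,10R)-eudesma-4,11-dien-3-one], via aldol ketol 8 (not isolated)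
Conditions: NaOMe, MeOH, rt → 50 °C
Reagents that add atoms: none
Why: Intramolecular aldol condensation of the 1,5-diketone (second half of the Robinson annulation) can only close the six-membered ring A and creates no new stereocenter.

Step 5
Reactants: 9 ent-α-cyperone
Product: 11 ent-carissone [(7S,10R)-11-hydroxyeudesm-4-en-3-one], via organomercurial 10 (not isolated)
Conditions: Hg(OAc)2, THF–H2O, rt; then 3 M NaOH, NaBH4, 0 °C, brief
Reagents that add atoms: water, O
Why: Oxymercuration–demercuration gives Markovnikov hydration of the electron-rich 1,1-disubstituted alkene while the conjugated enone double bond is inert, as in the known α-cyperone to carissone conversion.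

Step 6
Reactants: 11 ent-carissone
Product: 12 (7S,10R)-11-(triethylsilyloxy)eudesm-4-en-3-one
Conditions: TESOTf, 2,6-lutidine, CH2Cl2, −78 → 0 °C
Reagents that add atoms: triethylsilyl triflate, CC[Si](CC)(CC)OS(=O)(=O)C(F)(F)F
Why: Silyl triflate silylation protects the tertiary alcohol so that no alkoxide interferes with the triflation and enolate steps that follow.

Step 7
Reactants: 12 silyl ether enone
Product: 14 (5S,7S,10R)-11-(triethylsilyloxy)eudesm-3-en-3-yl triflate, via lithium enolate 13 (not isolated)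
Conditions: Li, NH3 (l), THF, t-BuOH (1 equiv), −78 °C; remove NH3; PhNTf2, THF, 0 °C
Reagents that add atoms: N-phenylbis(trifluoromethanesulfonimide), O=S(=O)(N(c1ccccc1)S(=O)(=O)C(F)(F)F)C(F)(F)F
Why: Birch-type reduction of the octalone protonates C5 axially to give the trans-fused decalin (H5 opposite the Me face), and the regiodefined 3-enolate is trapped as its triflate.

Step 8
Reactants: 14 enol triflate
Product: 15 (5S,7S,10S)-11-(triethylsilyloxy)eudesm-3-ene (TES ether of ent-α-eudesmol)
Conditions: Pd(OAc)2 (cat.), PPh3, n-Bu3N, HCO2H, DMF, 60 °C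
Reagents that add atoms: none
Why: Palladium-catalysed formate reduction of an enol triflate (Cacchi reduction) replaces OTf by H without moving the double bond or touching a stereocenter.

Step 9
Reactants: 15 alkene
Product: 16 (5S,7S,10R)-11-(triethylsilyloxy)eudesm-3-en-2-one
Conditions: CrO3, 3,5-dimethylpyrazole, CH2Cl2, −20 °C
Reagents that add atoms: chromium trioxide, O=[Cr](=O)=O
Why: Allylic oxidation with the CrO3–3,5-dimethylpyrazole complex attacks the ring CH2 next to the CH end of the trisubstituted alkene (C2), in analogy with the 7-oxidation of 5-ene steroids, and gives the conjugated enone.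

Step 10
Reactants: 16 enone
Product: 17 (2R,5S,7S,10R)-11-(triethylsilyloxy)eudesm-3-en-2-ol (2-OH on the Me face)
Conditions: LiBH(s-Bu)3, THF, −78 °C; H2O
Reagents that add atoms: none
Why: The bulky hydride reduces the β,β-disubstituted enone 1,2 and approaches C2 from the face opposite the axial C10 methyl (1,3-diaxial shielding), which places the new hydroxyl pseudo-axial on the Me face.

Step 11
Reactants: 17 allylic alcohol
Product: 18 (2R,3R,4S,5S,7S,10R)-3,4-epoxy-11-(triethylsilyloxy)eudesman-2-ol
Conditions: VO(acac)2 (cat.), t-BuOOH, CH2Cl2, 0 °C → rt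
Reagents that add atoms: tert-butyl hydroperoxide, CC(C)(C)OO
Why: Hydroxyl-directed vanadium-catalysed epoxidation (Sharpless–Michaelson) delivers oxygen syn to the pseudo-axial 2-OH, so the C4–O bond is formed on the Me face as the target requires.

Step 12
Reactants: 18 epoxy alcohol
Product: 19 (3S,4S,5S,7S,10R)-3,4-epoxy-11-(triethylsilyloxy)eudesman-2-one
Conditions: Dess–Martin periodinane, CH2Cl2, rt
Reagents that add atoms: none
Why: Dess–Martin oxidation converts the secondary alcohol into the ketone under neutral conditions that leave the epoxide and the silyl ether intact.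

Step 13
Reactants: 20 2,4,6-trihydroxybenzaldehyde
Product: 21 2-hydroxy-4,6-bis(methoxymethoxy)benzaldehyde
Conditions: MOMCl (2.2 equiv), i-Pr2NEt, CH2Cl2, 0 °C → rt
Reagents that add atoms: chloromethyl methyl ether, COCCl
Why: Williamson-type acetalisation protects the two free phenols, while the hydroxyl hydrogen-bonded to the aldehyde stays free.

Step 14
Reactants: 21 salicylaldehyde
Product: 22 tert-butyl 2-formyl-3,5-bis(methoxymethoxy)phenyl carbonate
Conditions: Boc2O, i-Pr2NEt, DMAP (cat.), THF, rt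
Reagents that add atoms: di-tert-butyl dicarbonate, CC(C)(C)OC(=O)OC(=O)OC(C)(C)C
Why: DMAP-catalysed O-acylation gives the aryl Boc carbonate that serves as a low-temperature o-quinone methide precursor.

Step 15
Reactants: 19 epoxy ketone; 22 aryl carbonate; 23 isobutylmagnesium bromide
Product: 28 3,4-epoxy-1-{(1R)-3-methyl-1-[2,4,6-tris(methoxymethoxy)phenyl]butyl}-11-(triethylsilyloxy)eudesman-2-one (1S; side chain opposite the Me face), via lithium enolate 24 (not isolated), via magnesium alkoxide 25 (not isolated), via o-quinone methide 26 (not isolated), via lithium phenoxide 27 (not isolated)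
Conditions: 19: LiN(i-Pr)2, THF, −78 °C; 22: 23, THF, −78 °C; mix, −78 → −20 °C; then MOMCl, 0 °C
Reagents that add atoms: chloromethyl methyl ether, COCCl
Why: Intermolecular Michael addition of the regiodefined enolate (C1 is the only enolisable position) to the o-quinone methide released by the Pettus cascade (Grignard addition, Boc shift, loss of tert-butyl carbonate): the enolate reacts on the face opposite the axial C10 methyl and the epoxide (sets C1), a closed lithium-bridged transition state with the isobutyl group of the (E)-quinone methide pointing outward sets C9' as R, and MOMCl caps the phenoxide so that no retro-Michael can follow.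

Step 16
Reactants: 28 epoxy ketone adduct
Product: 30 1-{(1R)-3-methyl-1-[2,4,6-tris(methoxymethoxy)phenyl]butyl}-11-(triethylsilyloxy)eudesm-2-en-4-ol (4-OH on the Me face), via hydrazone 29 (not isolated)
Conditions: N2H4·H2O, AcOH (cat.), MeOH, 0 °C → rt
Reagents that add atoms: none
Why: Wharton transposition (hydrazone formation, epoxide opening, loss of N2) removes the C2 oxygen and leaves the tertiary C4 alcohol with its C–O bond untouched, so C4 keeps the configuration set in step 11.

Step 17
Reactants: 30 allylic alcohol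
Product: 31 1-{(1R)-3-methyl-1-[2,4,6-tris(methoxymethoxy)phenyl]butyl}-11-(triethylsilyloxy)eudesman-4-ol
Conditions: H2 (1 atm), PtO2, EtOAc, rt
Reagents that add atoms: none
Why: Catalytic hydrogenation saturates the 2,3-double bond without creating a stereocenter, and platinum keeps hydrogenolysis of the allylic C–O bond low.

Step 18
Reactants: 31 saturated alcohol
Product: 32 3-formyl derivative of 31 (aryl = 3-formyl-2,4,6-tris(methoxymethoxy)phenyl)
Conditions: n-BuLi (2.2 equiv), TMEDA, THF, −78 → 0 °C; DMF, −78 → 0 °C; H2O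
Reagents that add atoms: N,N-dimethylformamide, CN(C)C=O
Why: Directed ortho-metalation between two MOM ethers followed by formylation with DMF; the tertiary alcohol is carried as its lithium alkoxide.

Step 19
Reactants: 32 monoaldehyde
Product: 34 3,5-diformyl derivative of 31 (aryl = 3,5-diformyl-2,4,6-tris(methoxymethoxy)phenyl), via lithium aminoalkoxide 33 (not isolated)
Conditions: N-methylpiperazine, n-BuLi, THF, −20 °C; n-BuLi, TMEDA, −20 → 0 °C; DMF; H2O
Reagents that add atoms: N,N-dimethylformamide, CN(C)C=O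
Why: Comins in situ protection of the aldehyde as an α-amino alkoxide allows a second directed ortho-metalation at the remaining position between two MOM ethers, and DMF then gives the dialdehyde.

Step 20
Reactants: 34 dialdehyde
Product: 35 target, 5-[(1R)-1-[(1S,4R,4aS,6S,8aR)-4-hydroxy-6-(2-hydroxypropan-2-yl)-4,8a-dimethyldecahydronaphthalen-1-yl]-3-methylbutyl]-2,4,6-trihydroxybenzene-1,3-dicarbaldehyde
Conditions: 2 M aq. HCl, MeOH–THF, 40 °C
Reagents that add atoms: none
Why: Acid-catalysed acetal cleavage removes the three aryl MOM ethers (activated by the ortho formyl groups) and the TES ether under conditions mild enough for the two tertiary alcohols.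

## Compound list

1 | (S)-(+)-carvone | CC1=CC[C@@H](CC1=O)C(C)=C | starting material
2 | (2S,5S)-dihydrocarvone | C[C@H]1CC[C@@H](CC1=O)C(C)=C | intermediate
3 | (S)-1-phenylethylamine | C[C@H](N)c1ccccc1 | starting material
4 | (1S)-N-[(5S)-2-methyl-5-(prop-1-en-2-yl)cyclohexylidene]-1-phenylethanamine (C2 epimers) | CC1CC[C@@H](CC1=N[C@@H](C)c1ccccc1)C(C)=C | intermediate
5 | ethyl vinyl ketone (pent-1-en-3-one) | CCC(=O)C=C | starting material
6 | (1S)-N-[(2R,5S)-2-methyl-2-(3-oxopentyl)-5-(prop-1-en-2-yl)cyclohexylidene]-1-phenylethanamine | CCC(=O)CC[C@@]1(C)CC[C@@H](CC1=N[C@@H](C)c1ccccc1)C(C)=C | intermediate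
7 | (2R,5S)-2-methyl-2-(3-oxopentyl)-5-(prop-1-en-2-yl)cyclohexan-1-one | CCC(=O)CC[C@@]1(C)CC[C@@H](CC1=O)C(C)=C | intermediate
8 | (7S,10R)-5-hydroxyeudesm-11-en-3-one (aldol ketol, C4 and C5 epimers) | C1CC(=O)C(C)C2(O)C[C@@H](C(C)=C)CC[C@]12C | intermediate
9 | ent-α-cyperone, (7S,10R)-eudesma-4,11-dien-3-one | C1CC(=O)C(C)=C2C[C@@H](C(C)=C)CC[C@]12C | intermediate
10 | (7S,10R)-12-(acetoxymercurio)-11-hydroxyeudesm-4-en-3-one (C11 epimers) | C1CC(=O)C(C)=C2C[C@@H](C(C)(O)C[Hg]OC(C)=O)CC[C@]12C | intermediate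
11 | ent-carissone, (7S,10R)-11-hydroxyeudesm-4-en-3-one | C1CC(=O)C(C)=C2C[C@@H](C(C)(C)O)CC[C@]12C | intermediate
12 | (7S,10R)-11-(triethylsilyloxy)eudesm-4-en-3-one | C1CC(=O)C(C)=C2C[C@@H](C(C)(C)O[Si](CC)(CC)CC)CC[C@]12C | intermediate
13 | lithium (5S,7S,10R)-11-(triethylsilyloxy)eudesm-3-en-3-olate | C1CC([O-])=C(C)[C@H]2C[C@@H](C(C)(C)O[Si](CC)(CC)CC)CC[C@]12C.[Li+] | intermediate
14 | (5S,7S,10R)-11-(triethylsilyloxy)eudesm-3-en-3-yl trifluoromethanesulfonate | C1CC(OS(=O)(=O)C(F)(F)F)=C(C)[C@H]2C[C@@H](C(C)(C)O[Si](CC)(CC)CC)CC[C@]12C | intermediate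
15 | (5S,7S,10S)-11-(triethylsilyloxy)eudesm-3-ene (TES ether of ent-α-eudesmol) | C1CC=C(C)[C@H]2C[C@@H](C(C)(C)O[Si](CC)(CC)CC)CC[C@]12C | intermediate
16 | (5S,7S,10R)-11-(triethylsilyloxy)eudesm-3-en-2-one | C1C(=O)C=C(C)[C@H]2C[C@@H](C(C)(C)O[Si](CC)(CC)CC)CC[C@]12C | intermediate
17 | (2R,5S,7S,10R)-11-(triethylsilyloxy)eudesm-3-en-2-ol | C1[C@@H](O)C=C(C)[C@H]2C[C@@H](C(C)(C)O[Si](CC)(CC)CC)CC[C@]12C | intermediate
18 | (2R,3R,4S,5S,7S,10R)-3,4-epoxy-11-(triethylsilyloxy)eudesman-2-ol | C1[C@@H](O)[C@H]3O[C@@]3(C)[C@H]2C[C@@H](C(C)(C)O[Si](CC)(CC)CC)CC[C@]12C | intermediate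
19 | (3S,4S,5S,7S,10R)-3,4-epoxy-11-(triethylsilyloxy)eudesman-2-one | C1C(=O)[C@H]3O[C@@]3(C)[C@H]2C[C@@H](C(C)(C)O[Si](CC)(CC)CC)CC[C@]12C | intermediate
20 | 2,4,6-trihydroxybenzaldehyde | O=Cc1c(O)cc(O)cc1O | starting material
21 | 2-hydroxy-4,6-bis(methoxymethoxy)benzaldehyde | O=Cc1c(O)cc(OCOC)cc1OCOC | intermediate
22 | tert-butyl 2-formyl-3,5-bis(methoxymethoxy)phenyl carbonate | O=Cc1c(OC(=O)OC(C)(C)C)cc(OCOC)cc1OCOC | intermediate
23 | isobutylmagnesium bromide | CC(C)C[Mg]Br | starting material
24 | lithium enolate of 19 (3,4-epoxy-11-(triethylsilyloxy)eudesm-1-en-2-olate) | C1=C([O-])[C@H]3O[C@@]3(C)[C@H]2C[C@@H](C(C)(C)O[Si](CC)(CC)CC)CC[C@]12C.[Li+] | intermediate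
25 | bromomagnesium 1-[2-(tert-butoxycarbonyloxy)-4,6-bis(methoxymethoxy)phenyl]-3-methylbutan-1-olate (racemic) | CC(C)CC(O[Mg]Br)c1c(OC(=O)OC(C)(C)C)cc(OCOC)cc1OCOC | intermediate
26 | (6E)-3,5-bis(methoxymethoxy)-6-(3-methylbutylidene)cyclohexa-2,4-dien-1-one | CC(C)C/C=C1/C(=O)C=C(OCOC)C=C1OCOC | intermediate
27 | lithium phenoxide Michael adduct (as 28 with one aryl O–Li in place of one OMOM) | CC(C)C[C@@H](c4c([O-])cc(OCOC)cc4OCOC)[C@@H]1C(=O)[C@H]3O[C@@]3(C)[C@H]2C[C@@H](C(C)(C)O[Si](CC)(CC)CC)CC[C@]12C.[Li+] | intermediate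
28 | 3,4-epoxy-1-{(1R)-3-methyl-1-[2,4,6-tris(methoxymethoxy)phenyl]butyl}-11-(triethylsilyloxy)eudesman-2-one (1S; side chain opposite the Me face, epoxide on the Me face) | CC(C)C[C@@H](c4c(OCOC)cc(OCOC)cc4OCOC)[C@@H]1C(=O)[C@H]3O[C@@]3(C)[C@H]2C[C@@H](C(C)(C)O[Si](CC)(CC)CC)CC[C@]12C | intermediate
29 | hydrazone of 28 | CC(C)C[C@@H](c4c(OCOC)cc(OCOC)cc4OCOC)[C@@H]1C(=NN)[C@H]3O[C@@]3(C)[C@H]2C[C@@H](C(C)(C)O[Si](CC)(CC)CC)CC[C@]12C | intermediate
30 | 1-{(1R)-3-methyl-1-[2,4,6-tris(methoxymethoxy)phenyl]butyl}-11-(triethylsilyloxy)eudesm-2-en-4-ol (4-OH on the Me face) | CC(C)C[C@@H](c4c(OCOC)cc(OCOC)cc4OCOC)[C@@H]1C=C[C@@](C)(O)[C@H]2C[C@@H](C(C)(C)O[Si](CC)(CC)CC)CC[C@]12C | intermediate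
31 | 1-{(1R)-3-methyl-1-[2,4,6-tris(methoxymethoxy)phenyl]butyl}-11-(triethylsilyloxy)eudesman-4-ol | CC(C)C[C@@H](c4c(OCOC)cc(OCOC)cc4OCOC)[C@@H]1CC[C@@](C)(O)[C@H]2C[C@@H](C(C)(C)O[Si](CC)(CC)CC)CC[C@]12C | intermediate
32 | monoaldehyde: 31 with a 3-formyl-2,4,6-tris(methoxymethoxy)phenyl ring | CC(C)C[C@@H](c4c(OCOC)c(C=O)c(OCOC)cc4OCOC)[C@@H]1CC[C@@](C)(O)[C@H]2C[C@@H](C(C)(C)O[Si](CC)(CC)CC)CC[C@]12C | intermediate
33 | dilithium aminoalkoxide of 32 (N-methylpiperazine adduct of the aldehyde, C4 alkoxide) | CC(C)C[C@@H](c4c(OCOC)c(C([O-])N5CCN(C)CC5)c(OCOC)cc4OCOC)[C@@H]1CC[C@@](C)([O-])[C@H]2C[C@@H](C(C)(C)O[Si](CC)(CC)CC)CC[C@]12C.[Li+].[Li+] | intermediate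
34 | dialdehyde: 31 with a 3,5-diformyl-2,4,6-tris(methoxymethoxy)phenyl ring | CC(C)C[C@@H](c4c(OCOC)c(C=O)c(OCOC)c(C=O)c4OCOC)[C@@H]1CC[C@@](C)(O)[C@H]2C[C@@H](C(C)(C)O[Si](CC)(CC)CC)CC[C@]12C | intermediate
35 | 5-[(1R)-1-[(1S,4R,4aS,6S,8aR)-4-hydroxy-6-(2-hydroxypropan-2-yl)-4,8a-dimethyldecahydronaphthalen-1-yl]-3-methylbutyl]-2,4,6-trihydroxybenzene-1,3-dicarbaldehyde | CC(C)C[C@@H](c1c(O)c(C=O)c(O)c(C=O)c1O)[C@@H]1CC[C@@](C)(O)[C@H]2C[C@@H](C(C)(C)O)CC[C@]12C | target

## Step count and risks

Total step count: 20. Longest linear sequence: 18 steps (steps 1–12 and 15–20, from (S)-carvone); the aryl carbonate branch adds steps 13 and 14.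

The three steps most likely to fail:

Step 15. The C1 configuration rests on solid steric grounds, but the C9' configuration depends on the quinone methide geometry and on a closed transition state, and the tert-butoxide set free can epimerise C1. The fallback sets out from 19. TBSOTf and Et3N give the tert-butyldimethylsilyl enol ether F1. F1 is combined with quinone methide 26 (made as before from 22 and 23) in an inverse-demand hetero-Diels–Alder reaction, whose endo transition state (silyloxy group under the heterodiene, isobutyl outward) gives the cis-fused 2-silyloxychroman F2 with the same sense at C1 and C9'. TBAF opens F2 to phenoxide 27, and MOMCl capping comes back to the route at 28.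

Step 16. The C2 ketone is flanked by the substituted C1 and the epoxide, so hydrazone formation may be slow and C1 may epimerise. The fallback sets out from 28. NaBH4 gives the epoxy alcohol F3; NaH, CS2 and MeI give the S-methyl xanthate F4; Bu3SnH with AIBN generates the C2 radical, which opens the epoxide and gives the tertiary allylic alcohol. This comes back to the route at 30.

Step 20. The acid strength needed for the tertiary TES ether may start to dehydrate the tertiary alcohols. The fallback sets out from 34. TBAF removes the silyl group first to give the tris-MOM dialdehyde diol F5; ZnBr2 with n-PrSH in CH2Cl2 then transfers the three MOM groups to sulfur under non-protic conditions. This comes back to the route at 35.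

## Further compounds

F1 | step 15 | tert-butyldimethylsilyl enol ether of 19 (2-silyloxy-1-ene) | C1=C(O[Si](C)(C)C(C)(C)C)[C@H]3O[C@@]3(C)[C@H]2C[C@@H](C(C)(C)O[Si](CC)(CC)CC)CC[C@]12C
F2 | step 15 | cis-fused 2-(tert-butyldimethylsilyloxy)chroman cycloadduct of F1 and 26 (aryl oxygen and C9' both on the face opposite the Me face) | CC(C)C[C@@H]4[C@@H]1[C@](O[Si](C)(C)C(C)(C)C)(Oc5cc(OCOC)cc(OCOC)c45)[C@H]3O[C@@]3(C)[C@H]2C[C@@H](C(C)(C)O[Si](CC)(CC)CC)CC[C@]12C
F3 | step 16 | 2-hydroxy compound from reduction of 28 (C2 epimers) | CC(C)C[C@@H](c4c(OCOC)cc(OCOC)cc4OCOC)[C@@H]1C(O)[C@H]3O[C@@]3(C)[C@H]2C[C@@H](C(C)(C)O[Si](CC)(CC)CC)CC[C@]12C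
F4 | step 16 | O-alkyl S-methyl xanthate of F3 (C2 epimers) | CC(C)C[C@@H](c4c(OCOC)cc(OCOC)cc4OCOC)[C@@H]1C(OC(=S)SC)[C@H]3O[C@@]3(C)[C@H]2C[C@@H](C(C)(C)O[Si](CC)(CC)CC)CC[C@]12C
F5 | step 20 | desilylated dialdehyde (34 with free 11-OH) | CC(C)C[C@@H](c4c(OCOC)c(C=O)c(OCOC)c(C=O)c4OCOC)[C@@H]1CC[C@@](C)(O)[C@H]2C[C@@H](C(C)(C)O)CC[C@]12C
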